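**Target:** compound 29 (CNP0343121.3), C[C@@]12C(=O)O[C@]3(CC[C@@H]1O)[C@@H]1CC[C@@H]4C[C@]1(C[C@]4(C)O)[C@@H](C(=O)O)[C@@H]32

## The problem

Compound 29 is a C16-hydrated 3β-hydroxy C19 gibberellin: cyclopentane ring B is fused on one side to ring A, which is spanned on its α face by the C19→C10 γ-lactone, and on the other, through the all-carbon quaternary C8 and the methine C9, to the bicyclo[3.2.1]octane of rings C and D. Atoms are numbered as in gibberellane (ring A C1–C5 and C10; ring B C5, C6, C8–C10; ring C C8, C9, C11–C14; ring D C8, C13–C16; C7 on C6, C17 on C16, C18 and C19 on C4), and α is the face of rings A and B that carries the lactone. Nine stereocentres must be set (C3, C4, C5, C6, C8, C9, C10, C13, C16); two are all-carbon quaternary (C4, C8) and two are fully substituted carbinol carbons (C10, C16). Only C13 needs an external source of chirality: it can direct methyl addition to C16, its one-atom link to C8 fixes C8, the cis preference of the B/C hydrindanone fixes C9, the convex face of that bicycle fixes C10, a tether from the C10 oxygen fixes C5 and C4, and C6 and C3 can be left to equilibration and to a bulky hydride. The sensitive groups are the β-hydroxy lactone (C3 epimerises by retro-aldol cleavage in base), the tertiary C16 carbinol (dehydration or rearrangement in strong acid) and the hindered C7 carboxyl (saponification would endanger the lactone). The feature that invites a cascade is C8: it is bonded to C9 of ring C and to C6, which carries the one-carbon unit C7, so an exocyclic C8=C6 methylene on a finished ring D can take up C9 from an alkenyl metal and then C7 from carbon monoxide.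

## Retrosynthesis

**29 ⇐ 28 ⇐ 27 (no skeletal bond).** The C7 acid is kept as its methyl ester 28 to the end and freed by thiolate demethylation, because hydroxide would attack the lactone and start the retro-aldol at C3. The 3β carbinol is traced to ketone 27: the axial 3β alcohol is the less stable epimer, so it is better made by equatorial hydride delivery than by any equilibrating C–C bond formation.

**27 ⇐ 26 ⇐ 25 (cut C3–C4).** Ring A is opened by a retro-aldol to aldehyde lactone 25. This is preferred over cutting C4–C5 last, which would require a fully substituted nucleophile to attack a carbon flanked by quaternary C10. The chain on C10 can reach only one face of the lactone enolate, so C4 is fixed by the ring. The C3 mixture in aldol 26 does not matter because oxidation converges it on 27.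

**25 ⇐ 24 ⇐ 22 (cut C4–C5).** The lactone C–C bond is cut to give propionate 22, in which C4, C18 and C19 hang from the C10 oxygen and C5=C6 is an enoate. The forward Michael addition is 5-exo, can only reach the α face of C5, and leaves C6 to be equilibrated trans to the new bond. This trades three stereocentres for one tertiary ester.

**22 ⇐ 20 (cut C10–C1 and O–C19).** The C1–C3 chain, with C3 masked as an acetal, and the propionyl group are removed to leave ene-keto ester 20. The forward addition must be 1,2 and from the convex β face of the cis-fused B/C bicycle.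

**20 ⇐ 18 ⇐ 16 (functional group level).** The C5=C6 bond comes from dehydrogenation of keto ester 18. The C9 hydrogen comes from hydrogenation of enone 16 followed by equilibration to the cis-fused hydrindanone. Ring B must therefore exist before C9 is set; in the open-chain ketone the preference would run the other way.

**16 ⇐ 15 (cut C5–C6).** Ring B is opened between the two α-carbons of a 1,4-dicarbonyl unit. This gives keto ester 15, whose methyl ketone (C5) and ester methylene (C6) are joined forward by oxidative enolate coupling. Halogenation at C5 followed by ester enolate alkylation was weighed against this and set aside: an α-halo ketone is far more acidic than the ester, so the ester enolate could not be formed in its presence.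

**15 ⇐ 12 + 13 + 14 (cut C8–C9 and C6–C7, key disconnection).** Both bonds to the C8/C6 unit are cut at once: iodoenone 12, carbon monoxide 13 and methanol 14. This removes ring C, the quaternary centre and the ester in one step and leaves a monocyclic precursor with two stereocentres. The forward cascade needs ring closure to be faster than capture of the first organopalladium by 13 and 14.

**12 ⇐ 11 ⇐ 9 + 10 (cut C9–I, then C9=C11).** The iodide is removed to enone 11, which is opened by cross-metathesis into allyl cyclopentane 9 and methyl vinyl ketone 10. Compound 10 supplies C9, C10 and C5 in one piece.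

**9 ⇐ 8 ⇐ 7 ⇐ 6 ⇐ 5 (C8=C6, C16–C17).** The methylene is traced to ketone 8, unmasked from ketal 7. The silyl ether 7 comes from carbinol 6, and 6 from methyl addition to ketone 5 trans to the allyl group.

**5 ⇐ 4 ⇐ 2 ⇐ 1 + 3 (cut C12–C13).** The only stereocentre that needs absolute control is made by auxiliary-directed allylation of commercial ketal ketone 1 with allyl bromide 3 through hydrazones 2 and 4.

## Roads not taken

**Alternative 1:** The cut is C4–C5 alone, made last and across a ring. In seven-membered β-keto lactone A1 the C19 carboxyl already esterifies the C10 oxygen and C3 is a ketone. A catalytic base would enolise C4, which adds transannularly to C5 of the ring B enoate and gives keto lactone A2, closing ring A and the γ-lactone together. A2 is the same compound as ketone 27 of the present route.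
- Merits: C4 and C5 are set in one base-catalysed step, and C3 arrives as the ketone, so no oxidation is needed.
- Weak points: A1 requires a medium-ring β-keto lactone built on a hindered tertiary alkoxide. The Michael step joins a fully substituted carbon to a centre next to quaternary C10 and is reversible. The whole B/C/D enoate must exist first.
- Comparison: in redox economy this road is better than the chosen endgame, which needs steps 17 and 18 to reach 27. The chosen plan sets against it a simple propionate donor, two ring closures of separately established types, and the fact that alternative 1 does not address C8 at all.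

**Alternative 2:** The cut is C6–C8, read as a ring contraction. Ring B is first six-membered, with C7 in the ring, in diazoketone A3. Irradiation in aqueous solvent expels nitrogen, C8 migrates from C7 to C6, and water adds to the ketene to give acid A4.
- Merits: the cis-fused precursor comes from a cycloaddition that sets quaternary C8 and C9 together. The Wolff step is dependable and leaves C7 at the acid level without any transition-metal cascade.
- Weak points: A4 lacks rings A and D, C13 and C16. The bicyclooctane must be built afterwards from a neopentyl ester on C8 and the ring C alkene. Absolute configuration has to come from an enantioselective cycloaddition, and the diazo group has to be placed regioselectively.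
- Comparison: for ring B alone this road is more reliable than the oxidative coupling of step 11. The chosen plan sets against it that ring D and both its stereocentres are in place before C8 is formed, that C8 is then fixed by geometry, and that C8–C9 and C6–C7 arise in one operation, which should make the route clearly shorter.

**Alternative 3:** The cuts are C5–C10 and O–C19. In keto enoate A5 a C10 ketone carries the C1–C3 chain and C6 carries an enoate made of C5, C4, C18 and C19. A divalent samarium reductant would turn the ketone into a ketyl that adds 5-exo to C5; the resulting samarium alkoxide acylates on C19 and gives lactone A6.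
- Merits: ring B, the lactone, C10 and C5 form in one mild step. A compound of the type of 24 is reached directly, where the chosen route spends steps 13 to 15.
- Weak points: A5 already needs C6, C8 and C9, two of them epimerisable next to carbonyl groups. The quaternary C8 with its C6–C7 arm must be made by some other method. The ketyl must choose the correct face relative to C9 and C6, and the reductant can also attack the enoate.
- Comparison: on the late stretch this road is shorter. The chosen plan sets against it that it solves the C8/C6–C7 problem, which A5 leaves open, and that it introduces every stereocentre under the control of one that is already present.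

Key step: step 10

Remark: the aqueous acid of step 16 is taken to hydrolyse the tertiary triethylsilyl ether together with the dioxolane; compounds 1, 3, 10, 13, 14, SAMP and [2-(1,3-dioxolan-2-yl)ethyl]magnesium bromide are taken as commercial.

## Route

Step 1
Reactants: 1 1,4-dioxaspiro[4.4]nonan-7-one
Product: 2 (S)-N-(1,4-dioxaspiro[4.4]nonan-7-ylidene)-2-(methoxymethyl)pyrrolidin-1-amine
Conditions: SAMP (1.05 equiv), 4 Å MS, cyclohexane, 60 °C
Reagents that add atoms: SAMP, (S)-1-amino-2-(methoxymethyl)pyrrolidine, COC[C@@H]1CCCN1N
Why: Condensation of a ketone with a 1,1-disubstituted hydrazine (first stage of the Enders SAMP-hydrazone method); no acid is added, so the dioxolane should survive.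

Step 2
Reactants: 2 SAMP hydrazone of 1; 3 allyl bromide
Product: 4 (S)-N-[(8R)-8-allyl-1,4-dioxaspiro[4.4]nonan-7-ylidene]-2-(methoxymethyl)pyrrolidin-1-amine
Conditions: LiN(i-Pr)2, THF, 0 °C; then 3, −100 °C → rt
Reagents that add atoms: none
Why: Enders hydrazone alkylation; the azaenolate should form at the less hindered methylene remote from the ketal (C13), and the chelated lithium directs the allyl group to the face that, for SAMP, gives the 13R centre (the sense that leads to (R)-2-alkylcycloalkanones).

Step 3
Reactants: 4 allylated SAMP hydrazone
Product: 5 (R)-8-allyl-1,4-dioxaspiro[4.4]nonan-7-one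
Conditions: sat. aq. oxalic acid, Et2O, rt
Reagents that add atoms: water, O
Why: Two-phase oxalic acid hydrolysis of the hydrazone, the mild cleavage used when the α-centre is epimerisable and an alkene rules out ozonolysis; the weak acid should leave the dioxolane intact and returns the auxiliary.

Step 4
Reactants: 5 (R)-8-allyl-1,4-dioxaspiro[4.4]nonan-7-one
Product: 6 (7S,8R)-8-allyl-7-methyl-1,4-dioxaspiro[4.4]nonan-7-ol (hydroxyl cis to allyl)
Conditions: MeMgBr, LaCl3·2LiCl (0.3 equiv), THF, −20 °C
Reagents that add atoms: methylmagnesium bromide, C[Mg]Br
Why: Lewis-acid-promoted Grignard 1,2-addition to a 2-substituted cyclopentanone; the methyl group should enter trans to the allyl group, placing the C16 oxygen cis to C12, and the lanthanum salt suppresses enolisation that would erode C13.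

Step 5
Reactants: 6 tertiary carbinol
Product: 7 triethyl{[(7S,8R)-8-allyl-7-methyl-1,4-dioxaspiro[4.4]nonan-7-yl]oxy}silane
Conditions: TESOTf, 2,6-lutidine, CH2Cl2, −78 → 0 °C
Reagents that add atoms: triethylsilyl trifluoromethanesulfonate, CC[Si](CC)(CC)OS(=O)(=O)C(F)(F)F
Why: Silylation of a hindered tertiary alcohol with a silyl triflate; the ether keeps the hydroxyl out of later iodination and palladium chemistry.

Step 6
Reactants: 7 silyl ether ketal
Product: 8 (3S,4R)-4-allyl-3-methyl-3-(triethylsilyloxy)cyclopentan-1-one
Conditions: PPTS, acetone–H2O (10:1), 50 °C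
Reagents that add atoms: water, O
Why: Acid-catalysed ketal hydrolysis under buffered pyridinium conditions, mild enough for the tertiary silyl ether and for the β-silyloxy ketone formed.

Step 7
Reactants: 8 β-silyloxy cyclopentanone
Product: 9 triethyl{[(1S,2R)-2-allyl-1-methyl-4-methylenecyclopentyl]oxy}silane
Conditions: Ph3PCH3Br, KOt-Bu, THF, 0 °C → rt
Reagents that add atoms: methyltriphenylphosphonium bromide, C[P+](c1ccccc1)(c1ccccc1)c1ccccc1.[Br-]
Why: Wittig methylenation of an unhindered cyclopentanone; the new CH2 is C6 and completes the C8=C6 acceptor.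

Step 8
Reactants: 9 methylenecyclopentane; 10 methyl vinyl ketone
Product: 11 (E)-5-[(1R,2S)-2-methyl-4-methylene-2-(triethylsilyloxy)cyclopentyl]pent-3-en-2-one
Conditions: second-generation Grubbs catalyst (5 mol %), 10 (3 equiv), CH2Cl2, 40 °C
Reagents that add atoms: none
Why: Olefin cross-metathesis of a terminal alkene with an electron-poor vinyl ketone, E-selective; the 1,1-disubstituted ring methylene is a much poorer partner and should stay untouched.

Step 9
Reactants: 11 E-enone
Product: 12 (Z)-3-iodo-5-[(1R,2S)-2-methyl-4-methylene-2-(triethylsilyloxy)cyclopentyl]pent-3-en-2-one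
Conditions: I2 (2 equiv), DMAP (0.2 equiv), pyridine–CH2Cl2 (1:1), rt, dark
Reagents that add atoms: iodine, [I][I]
Why: α-Iodination of an enone by amine-mediated addition–elimination (a Baylis–Hillman-type path); elimination gives the more stable Z isomer with acetyl trans to C12, and without water the isolated methylene only complexes iodine reversibly.

Step 10
Reactants: 12 (Z)-α-iodoenone; 13 carbon monoxide; 14 methanol
Product: 15 methyl 2-[(1S,5R,6S)-2-acetyl-6-methyl-6-(triethylsilyloxy)bicyclo[3.2.1]oct-2-en-1-yl]acetate
Conditions: Pd(OAc)2 (10 mol %), PPh3 (30 mol %), Et3N (3 equiv), 13 (1 atm), 14 (10 equiv), DMF, 70 °C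
Reagents that add atoms: none
Why: Domino Mizoroki–Heck cyclisation/alkoxycarbonylation, a known cascade for alkenyl halides tethered to 1,1-disubstituted alkenes. Zerovalent palladium inserts into the C9–I bond; the alkenylpalladium adds syn across C8=C6 in a 6-exo-trig closure that forms C8–C9 and ring C and leaves a neopentyl C6–Pd bond with no β-hydrogen. Insertion of 13 and methanolysis of the acylpalladium by 14 then form C6–C7 as the methyl ester, and triethylamine regenerates zerovalent palladium. The new centre C8 is controlled by C13: the three-atom tether leaves C13 on one face of ring D and can bridge to C8 only on that face, so a single bicyclo[3.2.1]octene diastereomer is expected. The selectivity needed is ring closure before capture of the first alkenyl- or acylpalladium by methanol; CO insertion is reversible and methanolysis is not, so 1 atm of CO and few equivalents of methanol should keep the acyl species in equilibrium with the cyclising alkenylpalladium. The Z geometry of 12 places C8 and C12 cis on C9=C11, as ring C requires, and quaternary-centre formation at the internal alkene carbon is the normal regiochemistry of exo closures.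

Step 11
Reactants: 15 bicyclic keto ester
Product: 16 B/C/D tricyclic enone ester (C10 ketone; C9=C11; C5 methylene; CO2Me on C6 as epimers; 16-OSiEt3)
Conditions: LiN(i-Pr)2 (2.2 equiv), THF, −78 °C; then Fe(acac)3 (2.2 equiv), −78 °C → rt, 0.01 M
Reagents that add atoms: none
Why: Intramolecular oxidative enolate coupling; the kinetic ketone enolate (C5) and the ester enolate (C6) are oxidised by trivalent iron and join as a 1,4-dicarbonyl unit, closing five-membered ring B, with the C6 mixture erased in step 13.

Step 12
Reactants: 16 tricyclic enone ester
Product: 18 cis-fused B/C/D keto ester (9β-H; C10 ketone; C6 ester epimers; 16-OSiEt3), via kinetic dihydro ketone 17 (not isolated)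
Conditions: H2 (1 atm), 10% Pd/C, EtOAc, rt; filter; then NaOMe (0.3 equiv), MeOH, rt
Reagents that add atoms: none
Why: Heterogeneous hydrogenation of the enone should add hydrogen from the open face on the side of the one-carbon bridge; methoxide then equilibrates C9 through the C10 enolate to the cis-fused hydrindanone (C10 anti to C15), the fusion preferred by hydrindan-1-ones with a quaternary carbon at the far ring-fusion position.

Step 13
Reactants: 18 cis-fused keto ester
Product: 20 ene-keto ester (C10 ketone; C5=C6; CO2Me on C6; 9β-H), via trimethylsilyl enol ether 19 (not isolated)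
Conditions: LiN(SiMe3)2, Me3SiCl, THF, −78 °C; then Pd(OAc)2 (10 mol %), O2 (1 atm), DMSO, rt
Reagents that add atoms: none
Why: Saegusa–Ito oxidation in its oxygen-coupled catalytic form; kinetic silylation takes the less hindered C5 methylene and divalent palladium removes the only β-hydrogen available (on C6), giving the C5=C6 bond.

Step 14
Reactants: 20 ene-keto ester
Product: 22 C10 propionate of the tertiary allylic carbinol (2-(1,3-dioxolan-2-yl)ethyl chain on C10β; oxygen α), via tertiary carbinol 21 (not isolated)
Conditions: BrMgCH2CH2CH(OCH2CH2O) (1.5 equiv), LaCl3·2LiCl (1 equiv), THF, −78 °C; then (EtCO)2O, DMAP, −78 °C → rt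
Reagents that add atoms: [2-(1,3-dioxolan-2-yl)ethyl]magnesium bromide, Br[Mg]CCC1OCCO1; propionic anhydride, CCC(=O)OC(=O)CC
Why: Lewis-acid-promoted Grignard 1,2-addition to an enone followed by acylation of the metal alkoxide in the same flask; attack on C10 should come from the convex β face of the cis-fused B/C bicycle, anti to C11, which places the oxygen α, and the lanthanum salt disfavours conjugate addition and enolisation at C9.

Step 15
Reactants: 22 propionate enoate
Product: 24 γ-lactone (C4–C5 bond; 6β-CO2Me; C4 epimers; acetal chain on C10; 16-OSiEt3), via kinetic Michael adduct 23 (not isolated)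
Conditions: KN(SiMe3)2 (1.1 equiv), THF, −78 → −20 °C; AcOH; then NaOMe (0.3 equiv), MeOH, 40 °C
Reagents that add atoms: none
Why: Intramolecular Michael addition of a propionate ester enolate to the enoate (5-exo-trig); the O10 tether reaches only the α face of C5, so the lactone is cis-fused and C5 is set. The competing enolate Claisen rearrangement would have to bond to fully substituted C6, and methoxide then equilibrates C6 to the ester trans to the new C4–C5 bond.

Step 16
Reactants: 24 γ-lactone acetal
Product: 25 aldehyde lactone (C3 aldehyde; free C16 hydroxyl; C4 epimers)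
Conditions: 2 M aq. HCl, THF, 40 °C
Reagents that add atoms: water, O
Why: Aqueous acid hydrolysis of the dioxolane, which should also cleave the tertiary triethylsilyl ether; the lactone, the methyl ester and the tertiary carbinol, itself a hydration product stable in dilute aqueous acid, are expected to survive.

Step 17
Reactants: 25 aldehyde lactone
Product: 26 3-hydroxy lactone methyl ester with ring A closed (C3 epimers)
Conditions: NaOMe (0.2 equiv), MeOH, 0 °C → rt
Reagents that add atoms: none
Why: Intramolecular aldol addition of the lactone enolate (C4) to the C3 aldehyde under equilibrating alkoxide conditions, the reverse of the known base-induced retro-aldol opening of 3-hydroxy gibberellin lactones; the chain on C10 reaches only one face of the enolate, so C4 is fixed with C18 exo, and both C3 epimers are carried on.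

Step 18
Reactants: 26 3-hydroxy lactone (C3 epimers)
Product: 27 3-oxo lactone methyl ester
Conditions: Dess–Martin periodinane, CH2Cl2, rt
Reagents that add atoms: none
Why: Dess–Martin oxidation of a secondary alcohol under neutral conditions converges both C3 epimers on one ketone; C4 bears no hydrogen and the tertiary C16 hydroxyl is inert.

Step 19
Reactants: 27 3-oxo lactone
Product: 28 methyl ester of the target (3β-hydroxy)
Conditions: K[HB(s-Bu)3] (2.5 equiv), THF, −78 °C; aq. KH2PO4 quench
Reagents that add atoms: none
Why: Reduction of a hindered cyclohexanone by a bulky trialkylborohydride; hydride takes the equatorial trajectory, avoiding the axial hydrogens on C1 and C5, and should give the axial 3β alcohol cis to C18, while the buffered cold quench prevents retro-aldol epimerisation of the alkoxide.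

Step 20
Reactants: 28 methyl ester
Product: 29 target acid (CNP0343121.3)
Conditions: LiSPr, HMPA, 0 °C → rt; aq. HCl to pH 3
Reagents that add atoms: none
Why: SN2 demethylation of the hindered methyl ester by thiolate in a dipolar aprotic solvent, which frees the C7 acid without acyl attack on the lactone; thiolate is too weak a base to start the retro-aldol at C3.

## Compound list

1 | 1,4-dioxaspiro[4.4]nonan-7-one | O=C1CCC2(C1)OCCO2 | starting material
2 | (S)-N-(1,4-dioxaspiro[4.4]nonan-7-ylidene)-2-(methoxymethyl)pyrrolidin-1-amine (C=N geometry not fixed) | COC[C@@H]1CCCN1N=C1CCC2(C1)OCCO2 | intermediate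
3 | allyl bromide | C=CCBr | starting material
4 | (S)-N-[(8R)-8-allyl-1,4-dioxaspiro[4.4]nonan-7-ylidene]-2-(methoxymethyl)pyrrolidin-1-amine | C=CC[C@@H]1CC2(CC1=NN1CCC[C@H]1COC)OCCO2 | intermediate
5 | (R)-8-allyl-1,4-dioxaspiro[4.4]nonan-7-one | C=CC[C@@H]1CC2(CC1=O)OCCO2 | intermediate
6 | (7S,8R)-8-allyl-7-methyl-1,4-dioxaspiro[4.4]nonan-7-ol | C=CC[C@@H]1CC2(C[C@]1(C)O)OCCO2 | intermediate
7 | triethyl{[(7S,8R)-8-allyl-7-methyl-1,4-dioxaspiro[4.4]nonan-7-yl]oxy}silane | C=CC[C@@H]1CC2(C[C@]1(C)O[Si](CC)(CC)CC)OCCO2 | intermediate
8 | (3S,4R)-4-allyl-3-methyl-3-(triethylsilyloxy)cyclopentan-1-one | C=CC[C@@H]1CC(=O)C[C@]1(C)O[Si](CC)(CC)CC | intermediate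
9 | triethyl{[(1S,2R)-2-allyl-1-methyl-4-methylenecyclopentyl]oxy}silane | C=CC[C@@H]1CC(=C)C[C@]1(C)O[Si](CC)(CC)CC | intermediate
10 | methyl vinyl ketone | CC(=O)C=C | starting material
11 | (E)-5-[(1R,2S)-2-methyl-4-methylene-2-(triethylsilyloxy)cyclopentyl]pent-3-en-2-one | CC(=O)/C=C/C[C@@H]1CC(=C)C[C@]1(C)O[Si](CC)(CC)CC | intermediate
12 | (Z)-3-iodo-5-[(1R,2S)-2-methyl-4-methylene-2-(triethylsilyloxy)cyclopentyl]pent-3-en-2-one | CC(=O)/C(I)=C/C[C@@H]1CC(=C)C[C@]1(C)O[Si](CC)(CC)CC | intermediate
13 | carbon monoxide | [C-]#[O+] | starting material
14 | methanol | CO | starting material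
15 | methyl 2-[(1S,5R,6S)-2-acetyl-6-methyl-6-(triethylsilyloxy)bicyclo[3.2.1]oct-2-en-1-yl]acetate | CC(=O)C1=CC[C@@H]2C[C@]1(C[C@]2(C)O[Si](CC)(CC)CC)CC(=O)OC | intermediate
16 | B/C/D tricyclic enone ester: ring B cyclopentanone (C10 ketone, C5 methylene, CO2Me on C6 as epimers) fused at C8–C9 to the bicyclooctene, C9=C11, 16-methyl, 16-OSiEt3 endo | O=C1C2=CC[C@@H]3C[C@]2(C[C@]3(C)O[Si](CC)(CC)CC)C(C(=O)OC)C1 | intermediate
17 | dihydro derivative of 16 as formed on hydrogenation (C9 and C6 not yet settled) | O=C1C2CC[C@@H]3C[C@]2(C[C@]3(C)O[Si](CC)(CC)CC)C(C(=O)OC)C1 | intermediate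
18 | cis-fused B/C/D keto ester, 9β-H (C6 epimers) | O=C1[C@@H]2CC[C@@H]3C[C@]2(C[C@]3(C)O[Si](CC)(CC)CC)C(C(=O)OC)C1 | intermediate
19 | C10 trimethylsilyl enol ether of 18 (C10=C5) | C[Si](C)(C)OC1[C@@H]2CC[C@@H]3C[C@]2(C[C@]3(C)O[Si](CC)(CC)CC)C(C(=O)OC)C=1 | intermediate
20 | ene-keto ester: C10 ketone, C5=C6, CO2Me on C6, 9β-H, 16-OSiEt3 | O=C1[C@@H]2CC[C@@H]3C[C@]2(C[C@]3(C)O[Si](CC)(CC)CC)C(C(=O)OC)=C1 | intermediate
21 | tertiary allylic carbinol: 10α-OH, 10β-[2-(1,3-dioxolan-2-yl)ethyl], C5=C6 enoate | O[C@]1(CCC2OCCO2)[C@@H]2CC[C@@H]3C[C@]2(C[C@]3(C)O[Si](CC)(CC)CC)C(C(=O)OC)=C1 | intermediate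
22 | propionate ester of 21 | CCC(=O)O[C@]1(CCC2OCCO2)[C@@H]2CC[C@@H]3C[C@]2(C[C@]3(C)O[Si](CC)(CC)CC)C(C(=O)OC)=C1 | intermediate
23 | kinetic Michael adduct: 19,10-γ-lactone with C4–C5 bond, C4 and C6 epimers | CC1C(=O)O[C@]2(CCC3OCCO3)[C@@H]3CC[C@@H]4C[C@]3(C[C@]4(C)O[Si](CC)(CC)CC)C(C(=O)OC)[C@@H]21 | intermediate
24 | equilibrated γ-lactone: 5β-H, 6β-CO2Me, C4 epimers, acetal chain on C10, 16-OSiEt3 | CC1C(=O)O[C@]2(CCC3OCCO3)[C@@H]3CC[C@@H]4C[C@]3(C[C@]4(C)O[Si](CC)(CC)CC)[C@@H](C(=O)OC)[C@@H]21 | intermediate
25 | aldehyde lactone: 3-oxopropyl chain on C10, free 16-OH, C4 epimers | CC1C(=O)O[C@]2(CCC=O)[C@@H]3CC[C@@H]4C[C@]3(C[C@]4(C)O)[C@@H](C(=O)OC)[C@@H]21 | intermediate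
26 | methyl ester of the target as a mixture of C3 epimers | C[C@@]12C(=O)O[C@]3(CCC1O)[C@@H]1CC[C@@H]4C[C@]1(C[C@]4(C)O)[C@@H](C(=O)OC)[C@@H]32 | intermediate
27 | 3-oxo analogue of the target methyl ester | C[C@@]12C(=O)O[C@]3(CCC1=O)[C@@H]1CC[C@@H]4C[C@]1(C[C@]4(C)O)[C@@H](C(=O)OC)[C@@H]32 | intermediate
28 | methyl ester of the target (3β-OH) | C[C@@]12C(=O)O[C@]3(CC[C@@H]1O)[C@@H]1CC[C@@H]4C[C@]1(C[C@]4(C)O)[C@@H](C(=O)OC)[C@@H]32 | intermediate
29 | CNP0343121.3: 3β,16-dihydroxy-16-methyl 19,10-lactone 7-acid, 16-hydroxyl endo to ring C | C[C@@]12C(=O)O[C@]3(CC[C@@H]1O)[C@@H]1CC[C@@H]4C[C@]1(C[C@]4(C)O)[C@@H](C(=O)O)[C@@H]32 | target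

## Step count and least certain steps

Total step count: 20. Longest linear sequence: 20 steps (fully linear from 1).

**Step 10 (key step).** The most likely failure is capture of the alkenyl- or acylpalladium by methanol before ring closure, giving direct methoxycarbonylation at C9. A second risk is slow CO uptake after closure, which would let the neopentylpalladium add back to C9=C11. Both arise because CO insertion into an alkenylpalladium is fast and the closing face of ring D also carries the endo silyloxy group. Fallback: ring closure and carbonylation are separated. From iodide 12, palladium-catalysed carboiodination (Pd[P(t-Bu)3]2, toluene, 100 °C) closes ring C with carbon–iodine reductive elimination and gives the neopentyl iodide 1-[1-(iodomethyl)-6-methyl-6-(triethylsilyloxy)bicyclo[3.2.1]oct-2-en-2-yl]ethan-1-one F1. Atom-transfer radical carbonylation of F1 (13, 14, K2CO3, hν) then gives ester 15, where the route is rejoined.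

**Step 11.** The most likely failure is intermolecular coupling or hydrogen abstraction by the oxidised ester enolate before it finds C5, because two different enolates must be oxidised and combined within one molecule. Fallback from 15 to 20, replacing steps 11 to 13: Riley oxidation (SeO2, dioxane–H2O) of the methyl ketone should give the keto aldehyde F2. Soft enolisation of the ester with TiCl4/Et3N and intramolecular aldol addition to the aldehyde forms C5–C6 and gives the 5-hydroxy keto ester F3. Hydrogenation as in step 12 gives the dihydro compound F4. Mesylation and DBU elimination then form C5=C6, equilibrate C9 and lead to 20.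

**Step 12.** The most likely failure is an insufficient thermodynamic bias at C9, since the position of the cis/trans hydrindanone equilibrium is not known for this bridged system and hydrogenation alone should deliver the wrong face. Fallback from 16 by kinetic control: HF·pyridine removes the silyl group to give the carbinol F5. Hydrogenation with [Ir(cod)(PCy3)(py)]PF6 in CH2Cl2 is directed by the endo C16 hydroxyl, which lies over the bridge-side face of C9=C11, and should give the 9β-H keto ester F6. Resilylation (TESOTf, 2,6-lutidine) returns to 18.

**Step 14.** The most likely failure is enolisation at C9 or conjugate addition to the doubly activated C5=C6 bond in place of carbonyl addition, because the acetal-bearing sp3 Grignard reagent is slow towards a ketone next to a quaternary centre. Fallback from 20: allylmagnesium bromide, which adds 1,2 through a cyclic transition state even to hindered enones, followed by propionic anhydride, gives the allyl propionate F7. Michael addition and equilibration as in step 15 give the allyl lactone F8. Hydroboration with 9-borabicyclononane and NaBO3 oxidation give the primary alcohol F9, and Dess–Martin oxidation gives the silylated aldehyde F10. 2 M HCl in THF removes the silyl group and rejoins the route at 25.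

**Step 17.** The most likely failure is diversion of the seco-aldehyde through enolisation at C2 or C6 instead of C4, leading to acyl transfer onto the lactone or the wrong aldol, because all three positions are deprotonated reversibly by alkoxide. Fallback from 25 to 27: Pinnick oxidation (NaClO2, NaH2PO4, 2-methyl-2-butene) gives the acid F11. Coupling with N,O-dimethylhydroxylamine (EDC) gives the Weinreb amide F12. LiN(i-Pr)2 (2.2 equiv, THF, −78 °C) forms the C16 alkoxide and selectively the more acidic lactone enolate, whose intramolecular acylation by the amide should give ketone 27 directly through the chelated tetrahedral intermediate, so that step 18 is no longer needed.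

## Further compounds

F1 | step 10 | 1-[1-(iodomethyl)-6-methyl-6-(triethylsilyloxy)bicyclo[3.2.1]oct-2-en-2-yl]ethan-1-one (configured as 15) | CC(=O)C1=CC[C@@H]2C[C@]1(C[C@]2(C)O[Si](CC)(CC)CC)CI
F2 | step 11 | keto aldehyde: 15 with the acetyl group oxidised to a glyoxyloyl group | O=CC(=O)C1=CC[C@@H]2C[C@]1(C[C@]2(C)O[Si](CC)(CC)CC)CC(=O)OC
F3 | step 11 | 5-hydroxy derivative of tricyclic enone ester 16 (C5 and C6 epimers) | O=C1C2=CC[C@@H]3C[C@]2(C[C@]3(C)O[Si](CC)(CC)CC)C(C(=O)OC)C1O
F4 | step 11 | 9,11-dihydro derivative of F3 | O=C1C2CC[C@@H]3C[C@]2(C[C@]3(C)O[Si](CC)(CC)CC)C(C(=O)OC)C1O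
F5 | step 12 | desilylated 16 (free 16-OH enone ester) | O=C1C2=CC[C@@H]3C[C@]2(C[C@]3(C)O)C(C(=O)OC)C1
F6 | step 12 | desilylated 18 (9β-H keto ester with free 16-OH) | O=C1[C@@H]2CC[C@@H]3C[C@]2(C[C@]3(C)O)C(C(=O)OC)C1
F7 | step 14 | 10β-allyl analogue of propionate 22 | CCC(=O)O[C@]1(CC=C)[C@@H]2CC[C@@H]3C[C@]2(C[C@]3(C)O[Si](CC)(CC)CC)C(C(=O)OC)=C1
F8 | step 14 | 10β-allyl analogue of lactone 24 | CC1C(=O)O[C@]2(CC=C)[C@@H]3CC[C@@H]4C[C@]3(C[C@]4(C)O[Si](CC)(CC)CC)[C@@H](C(=O)OC)[C@@H]21
F9 | step 14 | 3-hydroxypropyl lactone (16-OSiEt3) | CC1C(=O)O[C@]2(CCCO)[C@@H]3CC[C@@H]4C[C@]3(C[C@]4(C)O[Si](CC)(CC)CC)[C@@H](C(=O)OC)[C@@H]21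
F10 | step 14 | 16-O-triethylsilyl ether of aldehyde 25 | CC1C(=O)O[C@]2(CCC=O)[C@@H]3CC[C@@H]4C[C@]3(C[C@]4(C)O[Si](CC)(CC)CC)[C@@H](C(=O)OC)[C@@H]21
F11 | step 17 | C3 carboxylic acid from aldehyde 25 | CC1C(=O)O[C@]2(CCC(=O)O)[C@@H]3CC[C@@H]4C[C@]3(C[C@]4(C)O)[C@@H](C(=O)OC)[C@@H]21
F12 | step 17 | C3 N-methoxy-N-methylamide of F11 | CC1C(=O)O[C@]2(CCC(=O)N(C)OC)[C@@H]3CC[C@@H]4C[C@]3(C[C@]4(C)O)[C@@H](C(=O)OC)[C@@H]21
A1 | alternative 1 | seven-membered β-keto lactone with ring B enoate | CC1C(=O)O[C@]2(CCC1=O)[C@@H]1CC[C@@H]3C[C@]1(C[C@]3(C)O)C(C(=O)OC)=C2
A2 | alternative 1 | 3-oxo lactone methyl ester (same as 27) | C[C@@]12C(=O)O[C@]3(CCC1=O)[C@@H]1CC[C@@H]4C[C@]1(C[C@]4(C)O)[C@@H](C(=O)OC)[C@@H]32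
A3 | alternative 2 | six-membered 6-diazo-7-ketone of the ketal-protected cis-hydrindene ester | O1CCOC12[C@@H]3CC=CC[C@]3(C(=O)OC)C(=O)C(=[N+]=[N-])C2
A4 | alternative 2 | ring-contracted cis-hydrindene acid with C7 on C6 | O1CCOC12[C@@H]3CC=CC[C@]3(C(=O)OC)[C@@H](C(=O)O)C2
A5 | alternative 3 | C10 ketone with silyloxypropyl chain and C6-bound (E)-2-methylpropenoate | O=C(CCCO[Si](C)(C)C(C)(C)C)[C@@H]1CC[C@@H]2C[C@]1(C[C@]2(C)O)[C@@H](C(=O)OC)/C=C(\C)C(=O)OC
A6 | alternative 3 | B/C/D lactone lacking ring A (C4 epimers) | CC2C(=O)O[C@]3(CCCO[Si](C)(C)C(C)(C)C)[C@@H]1CC[C@@H]4C[C@]1(C[C@]4(C)O)[C@@H](C(=O)OC)[C@@H]32
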